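The route rests on taking both oxiranes of epoxytwinol A back to a C2-symmetric bis-quinone cage (isochroman numbering in each half). The key step exploits the unsubstituted C6=C7 bond of each quinone ring A, an enedione alkene between the C5 and C8 carbonyls and remote from the tetrasubstituted C4a=C8a fusion to pyran ring B. Hydroperoxide, guided by a chiral ammonium ion, adds there and closes both epoxides in one operation, making four C–O bonds and four stereocentres. The precursor is a bis(isochroman-5,8-dione) whose halves are bonded C1–C1′ and C4–C4′; it is built as an aromatic cage from a diarylhexanediol and oxidised last. Reduction of the two C8 carbonyls ends the synthesis.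

Key step: step 9

Numbering: each half is numbered as an isochroman (C1 = O–CH bridgehead, O2, C3 = CH–CH3, C4 = second bridgehead, C4a/C8a = ring fusion, C5–C8 = carbocycle, C5 peri to C4, C8 peri to C1; primes for the second half). Ring A is the carbocycle, ring B the pyran, ring C the eight-membered ring through C1, C8a, C4a, C4 of both halves.

Structure check: in 13–15 the oxirane lies on the ring-A face that carries that half's own O2–C3 bridge, the C8 hydroxyl lies on the opposite face, and the C3 methyl sits under C4a/C5 on the bridge face; the stereodescriptors of precursor, product and target agree and none needed correction.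

Assumption: the (S)-benzyl auxiliary (step 2) is taken as the matched sense; should a trial show the opposite, the (R)-auxiliary is used and nothing else changes. The catalyst pseudoenantiomer (step 9) is chosen by trial to deliver 14.

Step 1
Reactants: 1 2-(2,5-dimethoxyphenyl)acetic acid; 2 (S)-4-benzyl-1,3-oxazolidin-2-one
Product: 4 (S)-4-benzyl-3-[2-(2,5-dimethoxyphenyl)acetyl]-1,3-oxazolidin-2-one, via mixed pivalic anhydride 3 (not isolated)
Conditions: PivCl, Et3N, THF, −20 °C; then 2, LiCl, −20 °C → rt
Reagents that add atoms: none
Why: N-acylation of the oxazolidinone by the mixed anhydride, with LiCl making the carbamate nitrogen nucleophilic enough under triethylamine, is a standard one-flask imide synthesis and creates no stereocentre.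

Step 2
Reactants: 4 (S)-4-benzyl-3-[2-(2,5-dimethoxyphenyl)acetyl]-1,3-oxazolidin-2-one (two molecules)
Product: 6 (4S,4′S)-3,3′-[(2S,3S)-2,3-bis(2,5-dimethoxyphenyl)butanedioyl]bis(4-benzyl-1,3-oxazolidin-2-one), via lithium Z-enolate 5 (not isolated)
Conditions: LiN(i-Pr)2, THF, −78 °C; then TiCl4, −78 → 0 °C
Reagents that add atoms: none
Why: Oxidative homocoupling of a chiral imide enolate: tetravalent titanium oxidises the chelated lithium Z-enolate by one electron and the two α-carbons join on the faces turned away from the benzyl groups of their auxiliaries, which is expected to set both new benzylic centres S and so to give the C2-symmetric (threo) diarylsuccinyl unit.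

Step 3
Reactants: 6 the bis-imide
Product: 7 S,S′-diethyl (2S,3S)-2,3-bis(2,5-dimethoxyphenyl)butanebis(thioate)
Conditions: EtSH, n-BuLi, THF, 0 °C
Reagents that add atoms: ethanethiol, CCS
Why: Thiolate cleavage of an N-acyloxazolidinone: the soft, weakly basic lithium ethanethiolate attacks the exocyclic carbonyl even of a hindered imide and releases the auxiliary for recovery, and the benzylic stereocentres are not touched.

Step 4
Reactants: 7 the bis-thioester
Product: 8 (3S,4S)-3,4-bis(2,5-dimethoxyphenyl)hexane-2,5-dione
Conditions: MeZnCl, PdCl2(PPh3)2 (5 mol %), THF/toluene, rt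
Reagents that add atoms: methylzinc chloride, C[Zn]Cl
Why: Fukuyama ketone synthesis: zerovalent palladium formed from the precatalyst inserts into each C–S bond and the neutral methylzinc reagent delivers methyl, so the thioesters become methyl ketones without base and the enolisable α-aryl centres should keep their configuration.

Step 5
Reactants: 8 the diketone
Product: 9 (2R,3S,4S,5R)-3,4-bis(2,5-dimethoxyphenyl)hexane-2,5-diol
Conditions: (S)-2-methyl-CBS-oxazaborolidine (20 mol %), BH3·SMe2, THF, −20 °C
Reagents that add atoms: none
Why: Corey–Bakshi–Shibata reduction: the (S)-oxazaborolidine–borane complex distinguishes the methyl from the branched substituent of each ketone and should give the R carbinols, the same sense that Felkin–Anh attack anti to the α-aryl group favours, so hydroxyl and aryl end up syn along the chain (all-syn stereotetrad).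

Step 6
Reactants: 9 the diol
Product: 10 (3R,3′R,4S,4′S)-5,5′,8,8′-tetramethoxy-3,3′-dimethyl-4,4′-biisochroman
Conditions: CH2(OMe)2, BF3·OEt2, CH2Cl2, 0 °C → rt
Reagents that add atoms: dimethoxymethane, COCOC
Why: Oxa-Pictet–Spengler cyclisation: each secondary alcohol is converted by the formaldehyde acetal and BF3·OEt2 into an oxocarbenium ion that the neighbouring arene attacks at its free position ortho to the side chain and to a methoxy group, closing two six-membered pyran rings without creating a stereocentre or disturbing C3 and C4.

Step 7
Reactants: 10 the 4,4′-biisochroman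
Product: 12 tetramethoxy cage, (1S,1′S,3R,3′R,4S,4′S)-5,5′,8,8′-tetramethoxy-3,3′-dimethylbiisochroman bonded both C1–C1′ and C4–C4′, via dilithio bis-isochroman 11 (not isolated)
Conditions: t-BuLi (2.3 equiv), THF, −78 °C; then CuCl2 (2.5 equiv), −78 °C → rt
Reagents that add atoms: none
Why: α-Lithiation of the two benzylic O–CH2 groups (acidified by O2 and the arene, with the C8 methoxy group holding lithium) followed by oxidative coupling of the dilithio compound with divalent copper joins C1 to C1′ and closes ring C, and since the two carbons can only meet on the pyran faces that already carry the C4–C4′ bond, both new stereocentres are set as S by the geometry of the cage.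

Step 8
Reactants: 12 the tetramethoxy cage
Product: 13 bis-quinone cage (each ring A a 5,8-dione with C4a=C8a and C6=C7 double bonds)
Conditions: (NH4)2Ce(NO3)6, MeCN/H2O, 0 °C
Reagents that add atoms: water, O
Why: Oxidative demethylation of the two 1,4-dimethoxyarenes by tetravalent cerium in aqueous acetonitrile gives the p-quinones, and the benzylic carbons C1 and C4 are spared because the cage holds these bridgeheads pyramidal, so the cations or enols that normally erode such positions would need a bridgehead double bond (Bredt-type strain).

Step 9
Reactants: 13 the bis-quinone cage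
Product: 14 bis(epoxyquinone) cage, cis-6,7-oxirane on each ring A on the face of that ring's own O2–C3 bridge (6R,7S,6′R,7′S)
Conditions: t-BuOOH (2.5 equiv, in decane), N-benzylquinidinium or N-benzylquininium chloride (20 mol %, the pseudoenantiomer that delivers 14), NaOH (aq, 0.3 equiv), toluene, −10 °C
Reagents that add atoms: tert-butyl hydroperoxide, CC(C)(C)OO
Why: tert-Butyl peroxide anion, carried into toluene as an ion pair with the chiral ammonium cation, adds in conjugate fashion to C6 or C7 of ring A, and the enolate so formed displaces tert-butoxide from the peroxide oxygen, which regenerates the base. The closest known reaction is the Weitz–Scheffer epoxidation of quinones in its cinchona phase-transfer form. Each oxirane closes by 3-exo-tet attack of the enolate carbon on the O–O bond, and the six-membered ring allows only the cis-epoxide. C6 and C7 of a ring are fixed together by the face on which the first C–O bond forms, which the ammonium ion has to steer to the face carrying that ring's own O2–C3 bridge, and because the C2 axis exchanges the two quinones one catalyst enantiomer serves both rings. Site selectivity is secured by the substrate, since C4a=C8a is tetrasubstituted and flanked by the bridgeheads, the bridgehead hydrogens cannot be removed to give enolates, and the first oxirane does not change the second ring. Facial selectivity is what the step needs and the substrate does not supply, because the cage lies far from C6=C7, so it rests on the catalyst.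

Step 10
Reactants: 14 the bis(epoxyquinone) cage
Product: 15 epoxytwinol A
Conditions: i-Bu2AlH (2.2 equiv), THF, −78 °C; aq KNaC4H4O6 work-up
Reagents that add atoms: none
Why: Coordination-directed 1,2-reduction of an α,β-epoxy ketone: the aluminium hydride binds the oxirane oxygen and the pyran O2, both on the same face beside C8, and delivers hydride to C8 from that face so that the hydroxyl comes out anti to the oxirane, while the C5 carbonyl is screened on this face by the C3 methyl group and is left as the enone.

Compound list
1 | 2-(2,5-dimethoxyphenyl)acetic acid | COc1ccc(OC)c(CC(=O)O)c1 | starting material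
2 | (S)-4-benzyl-1,3-oxazolidin-2-one | O=C1OC[C@H](Cc2ccccc2)N1 | starting material
3 | 2-(2,5-dimethoxyphenyl)acetic pivalic anhydride | COc1ccc(OC)c(CC(=O)OC(=O)C(C)(C)C)c1 | intermediate
4 | (S)-4-benzyl-3-[2-(2,5-dimethoxyphenyl)acetyl]-1,3-oxazolidin-2-one | COc1ccc(OC)c(CC(=O)N2[C@@H](Cc3ccccc3)COC2=O)c1 | intermediate
5 | lithium (Z)-enolate of 4 | COc1ccc(OC)c(/C=C(\O[Li])N2[C@@H](Cc3ccccc3)COC2=O)c1 | intermediate
6 | (4S,4′S)-3,3′-[(2S,3S)-2,3-bis(2,5-dimethoxyphenyl)butanedioyl]bis(4-benzyl-1,3-oxazolidin-2-one) | O=C(N1[C@@H](Cc2ccccc2)COC1=O)[C@H](c1cc(OC)ccc1OC)[C@@H](c1cc(OC)ccc1OC)C(=O)N1[C@@H](Cc2ccccc2)COC1=O | intermediate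
7 | S,S′-diethyl (2S,3S)-2,3-bis(2,5-dimethoxyphenyl)butanebis(thioate) | CCSC(=O)[C@H](c1cc(OC)ccc1OC)[C@@H](c1cc(OC)ccc1OC)C(=O)SCC | intermediate
8 | (3S,4S)-3,4-bis(2,5-dimethoxyphenyl)hexane-2,5-dione | CC(=O)[C@H](c1cc(OC)ccc1OC)[C@@H](c1cc(OC)ccc1OC)C(C)=O | intermediate
9 | (2R,3S,4S,5R)-3,4-bis(2,5-dimethoxyphenyl)hexane-2,5-diol | C[C@@H](O)[C@H](c1cc(OC)ccc1OC)[C@@H](c1cc(OC)ccc1OC)[C@@H](C)O | intermediate
10 | (3R,3′R,4S,4′S)-5,5′,8,8′-tetramethoxy-3,3′-dimethyl-4,4′-biisochroman | C[C@H]1OCc2c(OC)ccc(OC)c2[C@@H]1[C@H]1c2c(OC)ccc(OC)c2CO[C@@H]1C | intermediate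
11 | 1,1′-dilithio derivative of 10 (configurationally labile at C1, C1′) | C[C@H]1OC([Li])c2c(OC)ccc(OC)c2[C@@H]1[C@H]1c2c(OC)ccc(OC)c2C([Li])O[C@@H]1C | intermediate
12 | tetramethoxy cage, (1S,1′S,3R,3′R,4S,4′S), halves bonded C1–C1′ and C4–C4′ | C[C@H]1O[C@H]2c3c(OC)ccc(OC)c3[C@@H]1[C@H]1c3c(OC)ccc(OC)c3[C@@H]2O[C@@H]1C | intermediate
13 | bis-quinone cage (5,8:5′,8′-tetraone of 12 without the methyl groups on oxygen) | C[C@H]1O[C@H]2C3=C(C(=O)C=CC3=O)[C@@H]1[C@H]1C3=C(C(=O)C=CC3=O)[C@@H]2O[C@@H]1C | intermediate
14 | bis(epoxyquinone) cage, (6R,7S,6′R,7′S)-6,7:6′,7′-bis-epoxide of 13, oxiranes syn to the O2–C3 bridges | C[C@H]1O[C@H]2C3=C(C(=O)[C@@H]4O[C@@H]4C3=O)[C@@H]1[C@H]1C3=C(C(=O)[C@H]4O[C@H]4C3=O)[C@@H]2O[C@@H]1C | intermediate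
15 | epoxytwinol A (each half 1S,3R,4S,6R,7R,8S; C8–OH anti to the oxirane, C5 ketone) | C[C@H]1O[C@H]2C3=C(C(=O)[C@@H]4O[C@@H]4[C@H]3O)[C@@H]1[C@H]1C3=C([C@H](O)[C@H]4O[C@H]4C3=O)[C@@H]2O[C@@H]1C | target

Total steps: 10. Longest linear sequence: 10 steps (1 → 15).

Steps most likely to fail

Step 9. The peroxide may add to the ring-A face turned away from the O2–C3 bridge in one or both rings, because the reacting alkene is far from every stereocentre and catalyst control may be weak; base may also open the oxiranes once formed. Fallback: control is moved from the catalyst to chelation, separation and recycling. Setting out from 13, the epoxidation is run with t-BuOOLi (from t-BuOOH and n-BuLi) in THF at −78 → −20 °C, where lithium held by the pyran O2 on the required face can guide the peroxide. Compound 14 is separated by chromatography from the singly mismatched bis(epoxyquinone) F1 and the doubly mismatched bis(epoxyquinone) F2. These two are deoxygenated with Zn in AcOH to the bis-hydroquinone cage F3, which FeCl3 in aqueous MeCN reoxidises to 13 for another pass. The fallback rejoins the route at 14.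

Step 7. Lithiation may occur at an aryl C–H instead of C1, the α-lithio ether may undergo Wittig rearrangement, or the oxidant may give intermolecular coupling in place of closure of ring C. Fallback: the C1–C1′ bond is made reductively from carbonyl groups instead of oxidatively from carbanions. Setting out from 10, DDQ (2.2 equiv) in wet CH2Cl2 oxidises both benzylic O–CH2 groups to the bis-lactol F4. Through its open dialdehyde form, SmI2 in THF/HMPA effects intramolecular pinacol coupling to the ring-C tetraol F5 (either diol configuration serves). Camphorsulfonic acid in CH2Cl2 then ionises the two benzylic carbinols, and the C3 and C3′ hydroxyls trap the cations on the only faces the ring allows, which returns the route to 12.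

Step 10. Hydride may arrive on the face away from the oxirane (hydroxyl syn to the oxirane), attack C5, or reduce more than one carbonyl per ring.

Further compounds
F1 | step 9 | singly mismatched bis(epoxyquinone): oxirane of one ring A on the face away from its O2–C3 bridge | C[C@H]1O[C@H]2C3=C(C(=O)[C@H]4O[C@H]4C3=O)[C@@H]1[C@H]1C3=C(C(=O)[C@H]4O[C@H]4C3=O)[C@@H]2O[C@@H]1C
F2 | step 9 | doubly mismatched bis(epoxyquinone): both oxiranes on the faces away from the O2–C3 bridges | C[C@H]1O[C@H]2C3=C(C(=O)[C@H]4O[C@H]4C3=O)[C@@H]1[C@H]1C3=C(C(=O)[C@@H]4O[C@@H]4C3=O)[C@@H]2O[C@@H]1C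
F3 | step 9 | bis-hydroquinone cage (5,8,5′,8′-tetrahydroxy analogue of 12) | C[C@H]1O[C@H]2c3c(O)ccc(O)c3[C@@H]1[C@H]1c3c(O)ccc(O)c3[C@@H]2O[C@@H]1C
F4 | step 7 | bis-lactol, 1,1′-dihydroxy derivative of 10 (anomer mixture) | C[C@H]1OC(O)c2c(OC)ccc(OC)c2[C@@H]1[C@H]1c2c(OC)ccc(OC)c2C(O)O[C@@H]1C
F5 | step 7 | ring-C tetraol: C1 and C1′ bonded and each bearing OH, pyran rings open, C3 and C3′ as free (R)-carbinols | C[C@@H](O)[C@@H]1c2c(OC)ccc(OC)c2C(O)C(O)c2c(OC)ccc(OC)c2[C@H]1[C@@H](C)O
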